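**Plan**
1. Ring A is numbered C1′ (acyl), C2′ (OH), C3′ (prenyl), C4′ (OH), C5′ (prenyl), C6′ (H). The ketone C=O, C2′–O and C4′–O stand in a 1,3,5-relation and C6′ is at the aldehyde level. Ring A plus the ketone is therefore the folded form of a 2,4-diprenyl-3,5,7-trioxo aldehyde chain, and the target (C25H30O4) is an isomer of a 2-(acylmethyl)-4-pyranone.
2. The first cut is C1′–C6′ (aldol/Knoevenagel), with the chain masked as the pyranone. The second cut is C1′–C(=O), the bond that the first chain extension on the aroyl starter makes in chalcone biosynthesis. This gives 2-methyl-3,5-diprenyl-4-pyranone and the Weinreb amide of phloretic acid (ring B is bought).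
3. The pyranone is cut at C2–C3 (acetyl) and C5–C6 (aminomethylene). This leads back to the symmetrical ketone 2,10-dimethylundeca-2,9-dien-6-one, whose two α-carbons already carry both prenyl groups. The ketone comes from 6-methylhept-5-en-2-one and prenyl bromide.
4. The forward order is ketone, enaminone, pyranone (a temporary ring), then lateral acylation to join the halves. Methoxide then opens the pyranone and the chain refolds, so ring A arises last with all five substituents in place. No arene substitution, no acid on a prenylphenol and no protecting group is needed.
5. The target has no stereocentre and no E/Z-isomeric alkene, so nothing has to be set.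

Key step: step 5

Remark: LDA, LiHMDS and NaOMe are taken as commercial solutions, so no reagent is generated in the flask.

Step 1
Reactants: 1 6-methylhept-5-en-2-one; 2 prenyl bromide (1-bromo-3-methylbut-2-ene)
Product: 3 2,10-dimethylundeca-2,9-dien-6-one
Conditions: LDA (1.05 equiv), THF, −78 °C; then 2, DMPU, −78 → 0 °C
Reagents that add atoms: none
Why: Kinetic enolate alkylation: LDA at −78 °C deprotonates the methyl ketone at the less hindered CH3 group and the reactive primary allylic bromide is displaced in an SN2 reaction before the enolate can equilibrate, which gives the symmetrical ketone whose two α-carbons each carry a prenyl group.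

Step 2
Reactants: 3 2,10-dimethylundeca-2,9-dien-6-one
Product: 4 (5E)-5-[(dimethylamino)methylidene]-2,10-dimethylundeca-2,9-dien-6-one
Conditions: t-BuOCH(NMe2)2 (1.2 equiv), toluene, 100 °C
Reagents that add atoms: tert-butoxybis(dimethylamino)methane (Bredereck's reagent), CN(C)C(OC(C)(C)C)N(C)C
Why: Aminomethylenation of an α-methylene ketone with Bredereck's reagent (condensation with loss of t-BuOH and Me2NH): both α-CH2 groups of 3 are equivalent, so no regiochemical question arises, and the vinylogous amide formed is too weakly acidic at its α′-carbon to condense a second time.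

Step 3
Reactants: 4 (5E)-5-[(dimethylamino)methylidene]-2,10-dimethylundeca-2,9-dien-6-one
Product: 6 2-methyl-3,5-bis(3-methylbut-2-enyl)-4H-pyran-4-one, via diketo enaminone 5 (not isolated)
Conditions: LDA (1.1 equiv), THF, −78 °C; MeC(O)N(OMe)Me, −78 → 0 °C; then AcOH, 50 °C
Reagents that add atoms: N-methoxy-N-methylacetamide, CC(=O)N(C)OC
Why: α′-Deprotonation of the tertiary enaminone and C-acylation with the Weinreb acetamide (Claisen-type acylation, in which the chelated adduct blocks proton exchange and double acylation) give 5 on acidification, whose enol oxygen adds to the protonated enaminone carbon and expels Me2NH (6-endo-trig addition-elimination), the standard enaminone route to 4-pyranones, in acetic acid that is too weak to protonate the prenyl double bonds.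

Step 4
Reactants: 7 3-(4-hydroxyphenyl)propanoic acid (phloretic acid)
Product: 9 3-(4-hydroxyphenyl)-N-methoxy-N-methylpropanamide, via acyl imidazolide 8 (not isolated)
Conditions: CDI (1.05 equiv), THF, 0 °C → rt; then MeNH(OMe)·HCl, rt
Reagents that add atoms: N,O-dimethylhydroxylamine hydrochloride, CNOC.Cl; 1,1'-carbonyldiimidazole, O=C(n1ccnc1)n1ccnc1 (supplies the imidazolyl group of 8 only)
Why: Weinreb amide formation by CDI activation: the carboxylic acid is converted to the acyl imidazolide 8 far faster than the phenol reacts, and the amine then displaces imidazole, so the phenol needs no protection.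

Step 5
Reactants: 6 2-methyl-3,5-bis(3-methylbut-2-enyl)-4H-pyran-4-one; 9 3-(4-hydroxyphenyl)-N-methoxy-N-methylpropanamide
Product: 12 gancaonin J, via acylmethylpyranone 10 (not isolated), via methoxyenone triketone 11 (not isolated)
Conditions: 6, LiHMDS (1.1 equiv), THF, −78 °C; add 9 pre-treated with LiHMDS (1.0 equiv), −78 → 0 °C; then NaOMe (4 equiv), degassed MeOH, 60 °C; cold 1 M HCl to pH 5
Reagents that add atoms: sodium methoxide, [Na+].[O-]C (supplies the methoxy group of 11 only, which is lost again on ring closure)
Why: LiHMDS removes a proton only from the vinylogous 2-methyl group of 6 (the prenyl CH2 groups on C3/C5 are cross-conjugated and C6–H is far less acidic), and this carbanion attacks the Weinreb carbonyl of the lithium phenoxide of 9 in a lateral Claisen-type acylation that makes the bond between the future C1′ and the ketone carbon and gives 10, an isomer of the target. Methoxide then adds to the unsubstituted C6 of the pyranone and expels the ring oxygen as the C2 enolate (ANRORC opening), which unmasks the poly-β-carbonyl chain 11 with C6 held as an electrophilic β-methoxyenone that can neither enolise nor be deformylated. The doubly activated methylene (future C1′) closes on C6 by 6-endo-trig addition-elimination (Knoevenagel-type, formally also a 6π closure of the trienolate), methoxide is returned, and tautomerisation gives ring A, with pyranone O1 ending as the chelated 2′-OH and the pyranone C=O as the 4′-OH. The closest known reaction types are the lateral acylation of 2-methyl-4-pyranones and the classical base-induced recyclisation of 2-(2-oxoalkyl)-4-pyranones (and the corresponding tetraketones) to 2,4-dihydroxyaryl ketones, the laboratory counterpart of polyketide folding. No stereocentre is formed. The step needs C- over O-closure and the right nucleophile: O-closure only regenerates 10, closure from the prenylated C3 would give a four-membered ring, the singly activated CH2 next to ring B cannot compete with the β-diketone methylene, and aromatisation makes the wanted path the only irreversible one, while the substituent pattern is already fixed by the pyranone.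

**Compound list**
1 | 6-methylhept-5-en-2-one | CC(=O)CCC=C(C)C | starting material
2 | prenyl bromide (1-bromo-3-methylbut-2-ene) | CC(C)=CCBr | starting material
3 | 2,10-dimethylundeca-2,9-dien-6-one | CC(C)=CCCC(=O)CCC=C(C)C | intermediate
4 | (5E)-5-[(dimethylamino)methylidene]-2,10-dimethylundeca-2,9-dien-6-one | CN(C)/C=C(/C(=O)CCC=C(C)C)CC=C(C)C | intermediate
5 | (5E)-5-[(dimethylamino)methylidene]-8-methyl-3-(3-methylbut-2-enyl)non-7-ene-2,4-dione (C3 labile, racemic) | CN(C)/C=C(/C(=O)C(CC=C(C)C)C(C)=O)CC=C(C)C | intermediate
6 | 2-methyl-3,5-bis(3-methylbut-2-enyl)-4H-pyran-4-one | CC1=C(CC=C(C)C)C(=O)C(CC=C(C)C)=CO1 | intermediate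
7 | 3-(4-hydroxyphenyl)propanoic acid (phloretic acid) | OC(=O)CCc1ccc(O)cc1 | starting material
8 | 3-(4-hydroxyphenyl)-1-(imidazol-1-yl)propan-1-one | O=C(CCc1ccc(O)cc1)n1ccnc1 | intermediate
9 | 3-(4-hydroxyphenyl)-N-methoxy-N-methylpropanamide | CON(C)C(=O)CCc1ccc(O)cc1 | intermediate
10 | 2-[4-(4-hydroxyphenyl)-2-oxobutyl]-3,5-bis(3-methylbut-2-enyl)-4H-pyran-4-one | O=C(CCc1ccc(O)cc1)CC1=C(CC=C(C)C)C(=O)C(CC=C(C)C)=CO1 | intermediate
11 | 9-(4-hydroxyphenyl)-1-methoxy-2,4-bis(3-methylbut-2-enyl)non-1-ene-3,5,7-trione (keto/enol tautomers, configuration not defined) | COC=C(CC=C(C)C)C(=O)C(CC=C(C)C)C(=O)CC(=O)CCc1ccc(O)cc1 | intermediate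
12 | gancaonin J, 1-[2,4-dihydroxy-3,5-bis(3-methylbut-2-enyl)phenyl]-3-(4-hydroxyphenyl)propan-1-one | CC(C)=CCc1cc(C(=O)CCc2ccc(O)cc2)c(O)c(CC=C(C)C)c1O | target

Total step count: 5. Longest linear sequence: 4 (steps 1, 2, 3, 5).

**Steps most likely to fail**

1. Step 5.
   - Risk: The delocalised carbanion may attack the amide slowly and be lost to proton exchange. After acylation, the anionic pyranone may resist addition of methoxide. The opened chain may also fragment by retro-Claisen cleavage faster than it folds.
   - Fallback: It sets out from 7 and comes back at 12. Friedel–Crafts acylation of commercial resorcinol with 7 in BF3·OEt2 at about 85 °C should give 1-(2,4-dihydroxyphenyl)-3-(4-hydroxyphenyl)propan-1-one F1. The same aryl–carbonyl bond is thus made before any acid-sensitive prenyl group is present. Double nuclear C-prenylation of the acylresorcinolate with 2 (KOH, MeOH/H2O, 0 °C → rt) at C3′ and C5′, followed by chromatographic separation from under-prenylated and O-prenylated material, should then deliver 12.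

2. Step 3.
   - Risk: The hindered secondary α′-carbanion may add sluggishly to the acetamide or merely deprotonate it. During the acid closure, an enol oxygen may add to a neighbouring prenyl double bond.
   - Fallback: It sets out from 4 and comes back at 5. Aldol addition of the α′-lithiated enaminone to acetaldehyde (LDA, THF, −78 °C) should give (5E)-5-[(dimethylamino)methylidene]-7-(1-hydroxyethyl)-2,10-dimethylundeca-2,9-dien-6-one F2, a diastereomer mixture of no consequence. Oxidation with NaHCO3-buffered Dess–Martin periodinane in CH2Cl2 should give 5, which closes to 6 as in the route.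

3. Step 1.
   - Risk: Proton transfer between product ketone and enolate may equilibrate the enolate. Alkylation would then also occur at the internal α-carbon and more than once.
   - Fallback: It sets out from 2 and comes back at 3. Double alkylation of commercial dimethyl 3-oxopentanedioate with 2 (K2CO3, acetone, reflux), once on each activated methylene, should give dimethyl 2,4-bis(3-methylbut-2-enyl)-3-oxopentanedioate F3. Saponification (aq. NaOH, MeOH), mild acidification and warming should remove both carboxyl groups and give 3 with the alkylation sites fixed by the ester groups.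

**Further compounds**
F1 | step 5 | 1-(2,4-dihydroxyphenyl)-3-(4-hydroxyphenyl)propan-1-one | O=C(CCc1ccc(O)cc1)c1ccc(O)cc1O
F2 | step 3 | (5E)-5-[(dimethylamino)methylidene]-7-(1-hydroxyethyl)-2,10-dimethylundeca-2,9-dien-6-one (diastereomer mixture) | CN(C)/C=C(/C(=O)C(CC=C(C)C)C(C)O)CC=C(C)C
F3 | step 1 | dimethyl 2,4-bis(3-methylbut-2-enyl)-3-oxopentanedioate | COC(=O)C(CC=C(C)C)C(=O)C(CC=C(C)C)C(=O)OC
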